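## Retrosynthetic overview

1. Target 13 ⇐ 12 ⇐ 11: the phenol is released from its acetate and the 1,3-diol (O7, O9) from a benzylidene acetal. Lignan numbering is used throughout: C7 is the benzylic carbinol carbon, C8 the aryl ether carbon, C9 the CH2OH carbon.
2. 11 ⇐ acid 7 + aryl bromide 9: the C7–aryl bond is made by Ni-electrocatalytic decarboxylative arylation. The enabling feature is that C7 is an oxygen-bearing sp3 carbon inside the O7–C7–C8–C9–O9 glycerol unit. Tied up as C4 of a 2-phenyl-1,3-dioxane it is an α-oxy radical site that a carboxyl group can deliver, and the ring-locked axial C8–OAr bond next to it steers the incoming aryl group trans.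
3. 7 ⇐ 4 + 5: the C8–OAr bond is made by Mitsunobu inversion of the C5 hydroxyl of a dioxane erythronate.
4. 4 ⇐ 1: periodate cleavage of 4,6-O-benzylidene-D-glucose excises C1 and C2, so C3–C6 become the dioxane acid skeleton with the C8 precursor stereocentre and the acetal lock in place.
5. Ring order: no ring is formed in the route. The 1,3-dioxane is carried from 1 and opened in step 7; both aryl rings are bought.

Key step: step 6

Assumption: 1 is used as the commercial anomeric mixture (drawn as the α-anomer); the anomeric carbon is excised in step 1, so its configuration has no bearing. Aldehyde 3 exists largely as a hydrate or dimeric hemiacetal and is used crude.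

## Route

Step 1
Reactants: 1 4,6-O-[(R)-benzylidene]-D-glucopyranose
Product: 3 (2R,4R,5R)-5-hydroxy-2-phenyl-1,3-dioxane-4-carbaldehyde (2,4-O-benzylidene-D-erythrose), via 3-O-formyl-2,4-O-benzylidene-D-erythrose 2 (not isolated)
Conditions: NaIO4 (2.1 equiv), NaHCO3, H2O, 0 °C to rt
Reagents that add atoms: none
Why: Malaprade glycol cleavage of the C1–C2 and C2–C3 bonds releases C2 as formic acid and leaves C1 as a formate ester on O5, which the bicarbonate buffer should hydrolyse; the carbinol carbon (later C8) and the (R)-acetal carbon are carried over from glucose unchanged.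

Step 2
Reactants: 3 (2R,4R,5R)-5-hydroxy-2-phenyl-1,3-dioxane-4-carbaldehyde
Product: 4 methyl (2R,4R,5R)-5-hydroxy-2-phenyl-1,3-dioxane-4-carboxylate
Conditions: Br2, NaHCO3, MeOH/H2O (9:1), 0 °C to rt, dark
Reagents that add atoms: methanol, CO
Why: Direct oxidative esterification of the aldehyde through its methyl hemiacetal with buffered bromine should leave the secondary alcohol and the acetal untouched; no stereocentre is created, and the trans-diequatorial arrangement is the favoured one.

Step 3
Reactants: 4 methyl (2R,4R,5R)-5-hydroxy-2-phenyl-1,3-dioxane-4-carboxylate; 5 4-allyl-2,6-dimethoxyphenol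
Product: 6 methyl (2R,4R,5S)-5-(4-allyl-2,6-dimethoxyphenoxy)-2-phenyl-1,3-dioxane-4-carboxylate
Conditions: PPh3, DIAD, toluene (high concentration), 0 °C to 40 °C
Reagents that add atoms: none
Why: Mitsunobu etherification with SN2 inversion at C5 sets C8 as (S) with the aryloxy group axial; the equatorial oxyphosphonium has no anti-periplanar hydrogen, so E2 is disfavoured, and the axial approach over the two ring oxygens is unhindered.

Step 4
Reactants: 6 methyl (2R,4R,5S)-5-(4-allyl-2,6-dimethoxyphenoxy)-2-phenyl-1,3-dioxane-4-carboxylate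
Product: 7 (2R,4R,5S)-5-(4-allyl-2,6-dimethoxyphenoxy)-2-phenyl-1,3-dioxane-4-carboxylic acid
Conditions: Me3SnOH (4 equiv), 1,2-dichloroethane, 70 °C; then cold 0.5 M HCl wash
Reagents that add atoms: trimethyltin hydroxide, C[Sn](C)(C)O
Why: Mild, weakly basic methyl ester cleavage with trimethyltin hydroxide is chosen because the axial aryloxy group is anti-periplanar to the acidic H4 and could be lost by β-elimination under hydroxide saponification.

Step 5
Reactants: 8 4-bromo-2,6-dimethoxyphenol
Product: 9 4-bromo-2,6-dimethoxyphenyl acetate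
Conditions: Ac2O, pyridine, DMAP (cat.), CH2Cl2, rt
Reagents that add atoms: acetic anhydride, CC(=O)OC(C)=O
Why: Standard phenol acetylation; the acetate masks the phenol during electrolysis and later removes the para electron donor, so that the benzylic C7–O bond is not ionised in step 7.

Step 6
Reactants: 7 (2R,4R,5S)-5-(4-allyl-2,6-dimethoxyphenoxy)-2-phenyl-1,3-dioxane-4-carboxylic acid; 9 4-bromo-2,6-dimethoxyphenyl acetate
Product: 11 4-[(2R,4R,5S)-5-(4-allyl-2,6-dimethoxyphenoxy)-2-phenyl-1,3-dioxan-4-yl]-2,6-dimethoxyphenyl acetate, via N-acyloxyphthalimide ester 10 (not isolated)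
Conditions: N-hydroxyphthalimide, DIC, NMP, rt (no amine base); then 9 (2 equiv), NiCl2·6H2O (20 mol %), 2,2'-bipyridine (20 mol %), AgNO3 (0.3 equiv), LiCl, NMP, Mg(+)/RVC(−), constant current, rt
Reagents that add atoms: none
Why: Single-electron reduction of the redox-active ester 10 cleaves the N–O bond and expels CO2 to give the α-oxy radical at C4 of the dioxane (C7 of the target), which is captured by the aryl–nickel species formed from 9 at the silver-modified cathode, and reductive elimination from Ni(III) forms the C7–aryl bond. The closest known reaction type is the Ag–Ni-electrocatalytic decarboxylative arylation of redox-active esters with aryl halides, established for α-alkoxy acids including cyclic acetal (dioxolane and 1,3-dioxane) acids. No ring is closed. The new stereocentre C7 is under substrate control: the equatorial phenyl of the benzylidene acetal locks the chair in which the C5 aryloxy group is axial, so the aryl group should be delivered to C4 along the axial trajectory anti to that C–O bond, on the face that carries only the axial acetal hydrogen, giving the 4,5-trans dioxane, that is the (7R,8S) erythro series, the same 1,2-trans outcome as for furanosyl and mannopyranosyl radicals. The step needs cross-coupling to outrun hydrodecarboxylation and dimerisation, retention of the β-aryloxy group and an untouched allyl group: an excess of bromide 9 serves the first, β-scission of an aryl ether from a carbon radical is slow and a nickel centre trans to the aryloxy group cannot syn-eliminate it, and the terminal alkene should be inert to Ni/bipyridine at room temperature. Because C4 becomes planar, its configuration in 7 is irrelevant.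

Step 7
Reactants: 11 4-[(2R,4R,5S)-5-(4-allyl-2,6-dimethoxyphenoxy)-2-phenyl-1,3-dioxan-4-yl]-2,6-dimethoxyphenyl acetate
Product: 12 4-[(1R,2S)-2-(4-allyl-2,6-dimethoxyphenoxy)-1,3-dihydroxypropyl]-2,6-dimethoxyphenyl acetate
Conditions: AcOH/H2O (4:1), 45 °C
Reagents that add atoms: none
Why: Acid hydrolysis of the benzylidene acetal proceeds through the oxocarbenium ion at the acetal carbon, so the C7–O and C9–O bonds stay intact and both stereocentres are retained; the para-acetoxy group disfavours benzylic ionisation, and the strain of the trans-4,5-disubstituted dioxane should ease the cleavage.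

Step 8
Reactants: 12 4-[(1R,2S)-2-(4-allyl-2,6-dimethoxyphenoxy)-1,3-dihydroxypropyl]-2,6-dimethoxyphenyl acetate
Product: 13 (1R,2S)-2-(4-allyl-2,6-dimethoxyphenoxy)-1-(4-hydroxy-3,5-dimethoxyphenyl)propane-1,3-diol
Conditions: K2CO3 (0.2 equiv), MeOH, 0 °C to rt; then aq. NH4Cl
Reagents that add atoms: none
Why: Base-catalysed transesterification (methanolysis) of the aryl acetate should release the phenol under conditions that touch neither the aryl ether nor the two carbinol stereocentres.

## Compound list

1 | 4,6-O-[(R)-benzylidene]-α-D-glucopyranose | C([C@@H]1[C@H]([C@@H]([C@H]([C@H](O1)O)O)O)O2)O[C@H]2c3ccccc3 | starting material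
2 | (2R,4R,5R)-4-formyl-2-phenyl-1,3-dioxan-5-yl formate (3-O-formyl-2,4-O-benzylidene-D-erythrose) | c1ccccc1[C@@H]2OC[C@@H](OC=O)[C@H](C=O)O2 | intermediate
3 | (2R,4R,5R)-5-hydroxy-2-phenyl-1,3-dioxane-4-carbaldehyde (2,4-O-benzylidene-D-erythrose) | c1ccccc1[C@@H]2OC[C@@H](O)[C@H](C=O)O2 | intermediate
4 | methyl (2R,4R,5R)-5-hydroxy-2-phenyl-1,3-dioxane-4-carboxylate | c1ccccc1[C@@H]2OC[C@@H](O)[C@H](C(=O)OC)O2 | intermediate
5 | 4-allyl-2,6-dimethoxyphenol | C=CCc1cc(OC)c(O)c(OC)c1 | starting material
6 | methyl (2R,4R,5S)-5-(4-allyl-2,6-dimethoxyphenoxy)-2-phenyl-1,3-dioxane-4-carboxylate | c1ccccc1[C@@H]2OC[C@H](Oc3c(OC)cc(CC=C)cc3OC)[C@H](C(=O)OC)O2 | intermediate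
7 | (2R,4R,5S)-5-(4-allyl-2,6-dimethoxyphenoxy)-2-phenyl-1,3-dioxane-4-carboxylic acid | c1ccccc1[C@@H]2OC[C@H](Oc3c(OC)cc(CC=C)cc3OC)[C@H](C(=O)O)O2 | intermediate
8 | 4-bromo-2,6-dimethoxyphenol | COc1cc(Br)cc(OC)c1O | starting material
9 | 4-bromo-2,6-dimethoxyphenyl acetate | COc1cc(Br)cc(OC)c1OC(C)=O | intermediate
10 | 1,3-dioxoisoindolin-2-yl (2R,4R,5S)-5-(4-allyl-2,6-dimethoxyphenoxy)-2-phenyl-1,3-dioxane-4-carboxylate | c1ccccc1[C@@H]2OC[C@H](Oc3c(OC)cc(CC=C)cc3OC)[C@H](C(=O)ON4C(=O)c5ccccc5C4=O)O2 | intermediate
11 | 4-[(2R,4R,5S)-5-(4-allyl-2,6-dimethoxyphenoxy)-2-phenyl-1,3-dioxan-4-yl]-2,6-dimethoxyphenyl acetate | c1ccccc1[C@@H]2OC[C@H](Oc3c(OC)cc(CC=C)cc3OC)[C@@H](c4cc(OC)c(OC(C)=O)c(OC)c4)O2 | intermediate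
12 | 4-[(1R,2S)-2-(4-allyl-2,6-dimethoxyphenoxy)-1,3-dihydroxypropyl]-2,6-dimethoxyphenyl acetate | C=CCc1cc(OC)c(O[C@@H](CO)[C@H](O)c2cc(OC)c(OC(C)=O)c(OC)c2)c(OC)c1 | intermediate
13 | (1R,2S)-2-(4-allyl-2,6-dimethoxyphenoxy)-1-(4-hydroxy-3,5-dimethoxyphenyl)propane-1,3-diol | C=CCc1cc(OC)c(O[C@@H](CO)[C@H](O)c2cc(OC)c(O)c(OC)c2)c(OC)c1 | target

## Step count and risks

Total steps: 8. Longest linear sequence: 7 (steps 1, 2, 3, 4, 6, 7, 8); step 5 is a one-step side branch.

**Step 6 (key step).** Aryl transfer to the C4 radical may show poor facial selectivity and lead into the cis-dioxane (threo) series. The aryloxy group may also be lost by β-elimination at an organonickel stage, or reduction of the redox-active ester may outrun oxidative addition of the aryl bromide. The fallback forms the same C7–aryl bond by polar addition; it sets out from 5 and 8 and comes back at 13. Commercial methyl (R)-glycerate would be silylated at the primary hydroxyl (TBSCl, imidazole) to methyl (R)-3-[(tert-butyldimethylsilyl)oxy]-2-hydroxypropanoate F1. Mitsunobu etherification of F1 with 5 (PPh3, DIAD, inversion) should give methyl (S)-2-(4-allyl-2,6-dimethoxyphenoxy)-3-[(tert-butyldimethylsilyl)oxy]propanoate F2. DIBAL-H at −78 °C would reduce F2 to (S)-2-(4-allyl-2,6-dimethoxyphenoxy)-3-[(tert-butyldimethylsilyl)oxy]propanal F3, to be used at once because α-aryloxy aldehydes racemise easily. Separately 8 would be silylated to (4-bromo-2,6-dimethoxyphenoxy)(tert-butyl)dimethylsilane F4. Bromine–lithium exchange on F4 (n-BuLi, THF, −78 °C) and addition of the aryllithium to F3 under non-chelating conditions should follow the polar Felkin–Anh model and give the anti (erythro) adduct (1R,2S)-2-(4-allyl-2,6-dimethoxyphenoxy)-3-[(tert-butyldimethylsilyl)oxy]-1-{4-[(tert-butyldimethylsilyl)oxy]-3,5-dimethoxyphenyl}propan-1-ol F5. Any threo isomer would be removed by chromatography, and TBAF in THF would then cleave both silyl ethers to give 13.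

**Step 3.** The hindered 2,6-dimethoxyphenoxide may attack the oxyphosphonium too slowly, so that alkylation of the reduced azodicarboxylate or elimination toward the unsaturated ester takes over. The fallback separates activation from displacement; it sets out from 4 and comes back at 6. Triflation of 4 (Tf2O, pyridine, CH2Cl2, −20 °C) would give methyl (2R,4R,5R)-2-phenyl-5-{[(trifluoromethyl)sulfonyl]oxy}-1,3-dioxane-4-carboxylate F6. SN2 displacement of the equatorial triflate by the caesium salt of 5 (Cs2CO3, MeCN, rt) should then give 6 with the same inversion.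

**Step 4.** Cleavage of the methyl ester may trigger β-elimination of the axial aryloxide across C4–C5. The fallback replaces the methyl ester by an ester that is removed without base; it sets out from 3 and comes back at 7. Pinnick oxidation of 3 (NaClO2, NaH2PO4, 2-methyl-2-butene, t-BuOH/H2O) would give (2R,4R,5R)-5-hydroxy-2-phenyl-1,3-dioxane-4-carboxylic acid F7. Alkylation with allyl bromide (KHCO3, DMF) would give allyl (2R,4R,5R)-5-hydroxy-2-phenyl-1,3-dioxane-4-carboxylate F8. Mitsunobu etherification of F8 with 5, as in step 3, should give allyl (2R,4R,5S)-5-(4-allyl-2,6-dimethoxyphenoxy)-2-phenyl-1,3-dioxane-4-carboxylate F9. Pd(PPh3)4 with morpholine in THF at rt would remove the allyl ester under neutral conditions and give 7; the C-allyl group on the arene does not ionise under these conditions.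

## Further compounds

F1 | step 6 | methyl (R)-3-[(tert-butyldimethylsilyl)oxy]-2-hydroxypropanoate | COC(=O)[C@H](O)CO[Si](C)(C)C(C)(C)C
F2 | step 6 | methyl (S)-2-(4-allyl-2,6-dimethoxyphenoxy)-3-[(tert-butyldimethylsilyl)oxy]propanoate | COC(=O)[C@@H](Oc1c(OC)cc(CC=C)cc1OC)CO[Si](C)(C)C(C)(C)C
F3 | step 6 | (S)-2-(4-allyl-2,6-dimethoxyphenoxy)-3-[(tert-butyldimethylsilyl)oxy]propanal | O=C[C@@H](Oc1c(OC)cc(CC=C)cc1OC)CO[Si](C)(C)C(C)(C)C
F4 | step 6 | (4-bromo-2,6-dimethoxyphenoxy)(tert-butyl)dimethylsilane | COc1cc(Br)cc(OC)c1O[Si](C)(C)C(C)(C)C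
F5 | step 6 | (1R,2S)-2-(4-allyl-2,6-dimethoxyphenoxy)-3-[(tert-butyldimethylsilyl)oxy]-1-{4-[(tert-butyldimethylsilyl)oxy]-3,5-dimethoxyphenyl}propan-1-ol | C=CCc1cc(OC)c(O[C@@H](CO[Si](C)(C)C(C)(C)C)[C@H](O)c2cc(OC)c(O[Si](C)(C)C(C)(C)C)c(OC)c2)c(OC)c1
F6 | step 3 | methyl (2R,4R,5R)-2-phenyl-5-{[(trifluoromethyl)sulfonyl]oxy}-1,3-dioxane-4-carboxylate | c1ccccc1[C@@H]2OC[C@@H](OS(=O)(=O)C(F)(F)F)[C@H](C(=O)OC)O2
F7 | step 4 | (2R,4R,5R)-5-hydroxy-2-phenyl-1,3-dioxane-4-carboxylic acid | c1ccccc1[C@@H]2OC[C@@H](O)[C@H](C(=O)O)O2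
F8 | step 4 | allyl (2R,4R,5R)-5-hydroxy-2-phenyl-1,3-dioxane-4-carboxylate | c1ccccc1[C@@H]2OC[C@@H](O)[C@H](C(=O)OCC=C)O2
F9 | step 4 | allyl (2R,4R,5S)-5-(4-allyl-2,6-dimethoxyphenoxy)-2-phenyl-1,3-dioxane-4-carboxylate | c1ccccc1[C@@H]2OC[C@H](Oc3c(OC)cc(CC=C)cc3OC)[C@H](C(=O)OCC=C)O2
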